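Ring C is cut at O1–C2 and C2–C3. C2, flanked by O1 and C3, is an aldehyde carbon in disguise, and C4 bears rings A and P (P = the phloroglucinol ring), both able to carry positive charge; ring B and C2 therefore come from 4-benzyloxybenzaldehyde, the rest from an ortho-hydroxy 1,1-diarylethylene. One chiral-acid-catalysed Prins-type annulation joins the two, closes ring C and sets C2. Its precursor is a 1,1-diarylethylene whose ring A carries the only free phenol, ortho to the alkene, with all other oxygens as benzyl ethers. Hydrogenation then sets C4 cis to C2 and frees the phenols, and ring P is acylated last.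

Key step: step 6

Assumption: the sense of induction of the chiral acid cannot be fixed on paper; the (R)-acid is written, and its mirror image is used instead if a first run delivers 2S.

**Step 1**
Reactants: 1 phloroglucinol triacetate
Product: 2 1,3,5-tris(benzyloxy)benzene
Conditions: BnCl (3.3 equiv), NaH (6.6 equiv), H2O (3 equiv, added slowly), DMF, 0 °C to rt
Reagents that add atoms: benzyl chloride, ClCc1ccccc1
Why: Williamson etherification in which NaOH made from NaH and water unmasks each phenoxide in the presence of benzyl chloride, so O-benzylation should outrun the C-benzylation that troubles free phloroglucinol.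

**Step 2**
Reactants: 2 1,3,5-tris(benzyloxy)benzene
Product: 3 2-bromo-1,3,5-tris(benzyloxy)benzene
Conditions: NBS (1.0 equiv), CH2Cl2, −78 °C to 0 °C
Reagents that add atoms: N-bromosuccinimide, O=C1CCC(=O)N1Br
Why: Electrophilic aromatic bromination; the three open ring positions of 2 are equivalent and one equivalent of NBS at low temperature should stop at the monobromide.

**Step 3**
Reactants: 4 2,4-dihydroxyacetophenone
Product: 5 1-[4-(benzyloxy)-2-hydroxyphenyl]ethanone
Conditions: BnBr (1.05 equiv), K2CO3, acetone, reflux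
Reagents that add atoms: benzyl bromide, BrCc1ccccc1
Why: Williamson etherification selective for the 4-hydroxyl, because the 2-hydroxyl is held in a hydrogen bond to the ketone and is far less nucleophilic.

**Step 4**
Reactants: 5 1-[4-(benzyloxy)-2-hydroxyphenyl]ethanone
Product: 6 N'-{(E)-1-[4-(benzyloxy)-2-hydroxyphenyl]ethylidene}-4-methylbenzenesulfonohydrazide
Conditions: TsNHNH2, MeOH, 60 °C
Reagents that add atoms: p-toluenesulfonohydrazide, Cc1ccc(cc1)S(=O)(=O)NN
Why: Hydrazone condensation of an aryl methyl ketone with tosylhydrazide, which the free phenol does not disturb; the hydrazone geometry has no bearing on later steps.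

**Step 5**
Reactants: 3 2-bromo-1,3,5-tris(benzyloxy)benzene; 6 N'-{(E)-1-[4-(benzyloxy)-2-hydroxyphenyl]ethylidene}-4-methylbenzenesulfonohydrazide
Product: 8 5-(benzyloxy)-2-{1-[2,4,6-tris(benzyloxy)phenyl]ethenyl}phenol, via diazoalkane 7 (not isolated)
Conditions: Pd2(dba)3 (2.5 mol %), XPhos (10 mol %), LiOtBu (3.5 equiv), 1,4-dioxane, 100 °C; then aq. NH4Cl
Reagents that add atoms: none
Why: Barluenga coupling, in which base converts 6 into diazoalkane 7, the arylpalladium bromide formed from 3 and zerovalent palladium takes it up as a carbene, and aryl migration followed by β-hydride elimination from the methyl group gives the alkene; XPhos is chosen for the 2,6-disubstituted bromide and the extra base carries the phenol through as its lithium salt.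

**Step 6**
Reactants: 8 5-(benzyloxy)-2-{1-[2,4,6-tris(benzyloxy)phenyl]ethenyl}phenol; 9 4-(benzyloxy)benzaldehyde
Product: 12 (2R)-7-(benzyloxy)-2-[4-(benzyloxy)phenyl]-4-[2,4,6-tris(benzyloxy)phenyl]-2H-chromene, via hemiacetal 10 (not isolated), via oxocarbenium ion 11 (not isolated)
Conditions: 9 (1.2 equiv), (R)-3,3'-bis(2,4,6-triisopropylphenyl)-H8-BINOL N-triflylphosphoramide (10 mol %), 5 Å molecular sieves, toluene, −40 °C; Et3N quench at −40 °C
Reagents that add atoms: none
Why: Proposed new method: the acid condenses the ring A phenol of 8 with 9 to hemiacetal 10 and ionises it to oxocarbenium ion 11, which stays paired with the chiral phosphoramide anion; the CH2 terminus of the diarylethylene then adds to C2 and the resulting C4 cation, stabilised by rings A and P, loses the C3 proton, so that O1–C2 and C2–C3 are formed and 12 results. The closest known reaction types are the achiral acid-mediated condensation of ortho-(1-arylvinyl)phenols with aldehydes to 2H-chromenes, asymmetric Prins and oxa-Pictet–Spengler cyclisations under chiral strong Brønsted acids, and the chiral N-triflylphosphoramide-catalysed closure of phenol-tethered 1,3-diarylallyl cations to 2,4-diaryl-2H-chromenes. Ring C closes in a 6-endo-trig mode, the only one open because attack through the internal alkene carbon would leave a primary cation. C2 is set by the catalyst: the anion covers one face of the oxocarbenium carbon, and the same ion-pair control would hold if the C2–C3 bond formed first and O1 closed onto the allyl cation. The step needs the alkene terminus to win over the open CH positions of ring P and over the ring A carbons, which the tether through O1 and the high π-nucleophilicity of the doubly aryl-substituted alkene should secure. The low temperature and the cold amine quench are meant to keep the C2–O1 bond from reopening under acid, which would erode the enantiomeric purity.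

**Step 7**
Reactants: 12 (2R)-7-(benzyloxy)-2-[4-(benzyloxy)phenyl]-4-[2,4,6-tris(benzyloxy)phenyl]-2H-chromene
Product: 13 2-[(2R,4R)-7-hydroxy-2-(4-hydroxyphenyl)-3,4-dihydro-2H-chromen-4-yl]benzene-1,3,5-triol
Conditions: H2 (1 atm), 10% Pd/C, EtOAc/MeOH 1:1, rt
Reagents that add atoms: none
Why: Heterogeneous hydrogenation with hydrogenolysis: hydrogen should add syn to C3=C4 from the face opposite the C2 aryl group, which sets C4 as R (2,4-cis), while the five benzyl ethers are cleaved and the cyclic C2–O1 ether, no longer allylic once the alkene is reduced, is kept under neutral conditions at room temperature.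

**Step 8**
Reactants: 13 2-[(2R,4R)-7-hydroxy-2-(4-hydroxyphenyl)-3,4-dihydro-2H-chromen-4-yl]benzene-1,3,5-triol; 14 9-phenylnonanoic acid
Product: 15 1-{2,4,6-trihydroxy-3-[(2R,4R)-7-hydroxy-2-(4-hydroxyphenyl)-3,4-dihydro-2H-chromen-4-yl]phenyl}-9-phenylnonan-1-one
Conditions: 14 (1.05 equiv), BF3·OEt2 (neat), 60 °C; then ice-water
Reagents that add atoms: none
Why: Friedel–Crafts acylation with a carboxylic acid activated by BF3, the usual way to acylphloroglucinols: ring P is by far the most nucleophilic ring, its two open positions are equivalent, and the first acyl group deactivates it towards a second.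

**Compound list**
1 | phloroglucinol triacetate (benzene-1,3,5-triyl triacetate) | CC(=O)Oc1cc(OC(C)=O)cc(OC(C)=O)c1 | starting material
2 | 1,3,5-tris(benzyloxy)benzene | c1ccc(COc2cc(OCc3ccccc3)cc(OCc3ccccc3)c2)cc1 | intermediate
3 | 2-bromo-1,3,5-tris(benzyloxy)benzene | Brc1c(OCc2ccccc2)cc(OCc2ccccc2)cc1OCc1ccccc1 | intermediate
4 | 2,4-dihydroxyacetophenone | CC(=O)c1ccc(O)cc1O | starting material
5 | 1-[4-(benzyloxy)-2-hydroxyphenyl]ethanone | CC(=O)c1ccc(OCc2ccccc2)cc1O | intermediate
6 | N'-{(E)-1-[4-(benzyloxy)-2-hydroxyphenyl]ethylidene}-4-methylbenzenesulfonohydrazide | C/C(=N\NS(=O)(=O)c1ccc(C)cc1)c1ccc(OCc2ccccc2)cc1O | intermediate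
7 | 5-(benzyloxy)-2-(1-diazoethyl)phenol (formed in the flask, present as its lithium phenoxide) | CC(=[N+]=[N-])c1ccc(OCc2ccccc2)cc1O | intermediate
8 | 5-(benzyloxy)-2-{1-[2,4,6-tris(benzyloxy)phenyl]ethenyl}phenol | C=C(c1ccc(OCc2ccccc2)cc1O)c1c(OCc2ccccc2)cc(OCc2ccccc2)cc1OCc1ccccc1 | intermediate
9 | 4-(benzyloxy)benzaldehyde | O=Cc1ccc(OCc2ccccc2)cc1 | starting material
10 | [5-(benzyloxy)-2-{1-[2,4,6-tris(benzyloxy)phenyl]ethenyl}phenoxy][4-(benzyloxy)phenyl]methanol (hemiacetal, either configuration at the carbinol carbon, formed in the flask) | C=C(c1ccc(OCc2ccccc2)cc1OC(O)c1ccc(OCc2ccccc2)cc1)c1c(OCc2ccccc2)cc(OCc2ccccc2)cc1OCc1ccccc1 | intermediate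
11 | [4-(benzyloxy)benzylidene][5-(benzyloxy)-2-{1-[2,4,6-tris(benzyloxy)phenyl]ethenyl}phenyl]oxonium (cation paired with the phosphoramide anion, formed in the flask) | C=C(c1ccc(OCc2ccccc2)cc1[O+]=Cc1ccc(OCc2ccccc2)cc1)c1c(OCc2ccccc2)cc(OCc2ccccc2)cc1OCc1ccccc1 | intermediate
12 | (2R)-7-(benzyloxy)-2-[4-(benzyloxy)phenyl]-4-[2,4,6-tris(benzyloxy)phenyl]-2H-chromene | C(c1ccccc1)Oc1cc(OCc2ccccc2)c(C2=C[C@H](c3ccc(OCc4ccccc4)cc3)Oc3cc(OCc4ccccc4)ccc32)c(OCc2ccccc2)c1 | intermediate
13 | 2-[(2R,4R)-7-hydroxy-2-(4-hydroxyphenyl)-3,4-dihydro-2H-chromen-4-yl]benzene-1,3,5-triol (2,4-cis) | Oc1cc(O)c([C@@H]2C[C@H](c3ccc(O)cc3)Oc3cc(O)ccc32)c(O)c1 | intermediate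
14 | 9-phenylnonanoic acid | OC(=O)CCCCCCCCc1ccccc1 | starting material
15 | 1-{2,4,6-trihydroxy-3-[(2R,4R)-7-hydroxy-2-(4-hydroxyphenyl)-3,4-dihydro-2H-chromen-4-yl]phenyl}-9-phenylnonan-1-one (2,4-cis) | O=C(CCCCCCCCc1ccccc1)c1c(O)cc(O)c([C@@H]2C[C@H](c3ccc(O)cc3)Oc3cc(O)ccc32)c1O | target

**Totals**
Total step count: 8. Longest linear sequence: 6 steps (steps 1, 2, 5, 6, 7, 8; the branch through steps 3, 4, 5, 6, 7, 8 is equally long).

**Steps most likely to fail**

Step 6 (Proposed new method). The facial control at C2 may be poor, or the enantiomeric purity may erode through acid-mediated reopening and reclosure of the C2–O1 bond. Friedel–Crafts hydroxyalkylation at the open positions of ring P or acid-induced oligomerisation of the electron-rich alkene may also take material away. The fallback uses known chemistry; it sets out from ketone 5, aldehyde 9 and bromide 3 and comes back at chromene 12. Claisen–Schmidt condensation of 5 with 9 (KOH, EtOH, rt) should give the 2'-hydroxychalcone (E)-1-[4-(benzyloxy)-2-hydroxyphenyl]-3-[4-(benzyloxy)phenyl]prop-2-en-1-one F1. Bromine–lithium exchange on 3 (n-BuLi, THF, −78 °C) gives 2,4,6-tris(benzyloxy)phenyllithium F2, which adds 1,2 to the ketone of F1 (phenol first deprotonated with NaH) to give the racemic tertiary allylic alcohol (E)-5-(benzyloxy)-2-{3-[4-(benzyloxy)phenyl]-1-hydroxy-1-[2,4,6-tris(benzyloxy)phenyl]prop-2-en-1-yl}phenol F3. The same chiral N-triflylphosphoramide in toluene at −78 °C then ionises F3 to the allyl cation contact ion pair, and O1 closes onto C2 to give 12; this asymmetric intramolecular allylic etherification is a known reaction type for 2,4-diaryl-2H-chromenes.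

Step 8. Hot Lewis acid may ionise the finished 4-arylflavan at C4 or open ring C at C2, which would scramble the cis relationship, and acylation may spill over to ring A or to oxygen. The fallback sets out from chromene 12 and comes back at target 15, so that acid never meets the free polyphenol. Homogeneous hydrogenation with [Ir(cod)(PCy3)(py)]PF6 and H2 in CH2Cl2 should reduce only the alkene, again anti to the C2 aryl group, and give (2R,4R)-7-(benzyloxy)-2-[4-(benzyloxy)phenyl]-4-[2,4,6-tris(benzyloxy)phenyl]chromane F4. Acid 14 and trifluoroacetic anhydride form 9-phenylnonanoic trifluoroacetic anhydride F5 in CH2Cl2 at 0 °C, which acylates the tris(benzyloxy)phenyl ring of F4 (Friedel–Crafts acylation, known for 1,3,5-trialkoxybenzenes) to give 1-{2,4,6-tris(benzyloxy)-3-[(2R,4R)-7-(benzyloxy)-2-[4-(benzyloxy)phenyl]-3,4-dihydro-2H-chromen-4-yl]phenyl}-9-phenylnonan-1-one F6. Hydrogenolysis of the five benzyl ethers of F6 (H2, 10% Pd/C, EtOAc/MeOH, rt) gives 15; the hydrogen-bonded aryl ketone should survive.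

Step 5. Oxidative addition of the hindered, electron-rich bromide may be slow, and the ortho-phenoxide diazoalkane may lose nitrogen or form azine before it is captured by palladium. The fallback sets out from ketone 5 and bromide 3 and comes back at precursor 8. Silylation of 5 (TBSCl, imidazole, DMF) gives 1-[4-(benzyloxy)-2-(tert-butyldimethylsilyloxy)phenyl]ethanone F7. Addition of 2,4,6-tris(benzyloxy)phenyllithium F2 (from 3, n-BuLi, THF, −78 °C) to the ketone gives racemic 1-[4-(benzyloxy)-2-(tert-butyldimethylsilyloxy)phenyl]-1-[2,4,6-tris(benzyloxy)phenyl]ethanol F8. Dehydration of this doubly benzylic tertiary alcohol (cat. PPTS, toluene, 50 °C) gives tert-butyl{5-(benzyloxy)-2-{1-[2,4,6-tris(benzyloxy)phenyl]ethenyl}phenoxy}dimethylsilane F9, and TBAF in THF at 0 °C removes the silyl group to give 8.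

**Further compounds**
F1 | step 6 | (E)-1-[4-(benzyloxy)-2-hydroxyphenyl]-3-[4-(benzyloxy)phenyl]prop-2-en-1-one | O=C(/C=C/c1ccc(OCc2ccccc2)cc1)c1ccc(OCc2ccccc2)cc1O
F2 | step 6 | 2,4,6-tris(benzyloxy)phenyllithium | [Li]c1c(OCc2ccccc2)cc(OCc2ccccc2)cc1OCc1ccccc1
F3 | step 6 | racemic (E)-5-(benzyloxy)-2-{3-[4-(benzyloxy)phenyl]-1-hydroxy-1-[2,4,6-tris(benzyloxy)phenyl]prop-2-en-1-yl}phenol | OC(/C=C/c1ccc(OCc2ccccc2)cc1)(c1ccc(OCc2ccccc2)cc1O)c1c(OCc2ccccc2)cc(OCc2ccccc2)cc1OCc1ccccc1
F4 | step 8 | (2R,4R)-7-(benzyloxy)-2-[4-(benzyloxy)phenyl]-4-[2,4,6-tris(benzyloxy)phenyl]chromane | c1ccc(COc2cc(OCc3ccccc3)c([C@@H]3C[C@H](c4ccc(OCc5ccccc5)cc4)Oc4cc(OCc5ccccc5)ccc43)c(OCc3ccccc3)c2)cc1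
F5 | step 8 | 9-phenylnonanoic trifluoroacetic anhydride | O=C(CCCCCCCCc1ccccc1)OC(=O)C(F)(F)F
F6 | step 8 | 1-{2,4,6-tris(benzyloxy)-3-[(2R,4R)-7-(benzyloxy)-2-[4-(benzyloxy)phenyl]-3,4-dihydro-2H-chromen-4-yl]phenyl}-9-phenylnonan-1-one | O=C(CCCCCCCCc1ccccc1)c1c(OCc2ccccc2)cc(OCc2ccccc2)c([C@@H]2C[C@H](c3ccc(OCc4ccccc4)cc3)Oc3cc(OCc4ccccc4)ccc32)c1OCc1ccccc1
F7 | step 5 | 1-[4-(benzyloxy)-2-(tert-butyldimethylsilyloxy)phenyl]ethanone | CC(=O)c1ccc(OCc2ccccc2)cc1O[Si](C)(C)C(C)(C)C
F8 | step 5 | racemic 1-[4-(benzyloxy)-2-(tert-butyldimethylsilyloxy)phenyl]-1-[2,4,6-tris(benzyloxy)phenyl]ethanol | CC(O)(c1ccc(OCc2ccccc2)cc1O[Si](C)(C)C(C)(C)C)c1c(OCc2ccccc2)cc(OCc2ccccc2)cc1OCc1ccccc1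
F9 | step 5 | tert-butyl{5-(benzyloxy)-2-{1-[2,4,6-tris(benzyloxy)phenyl]ethenyl}phenoxy}dimethylsilane | C=C(c1ccc(OCc2ccccc2)cc1O[Si](C)(C)C(C)(C)C)c1c(OCc2ccccc2)cc(OCc2ccccc2)cc1OCc1ccccc1
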